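**Retrosynthetic overview**
1. Target 23 ⇐ one-pot acid removal of four MOM ethers and the dioxolane from 22 ⇐ stereoretentive protodeboronation of the C2-boronate 21.
2. 21 ⇐ three-component Pd-catalysed enantioselective dearomative conjunctive coupling on benzofuran 9: C3–aryl bond from triflate 18, C2–aryl bond by 1,2-shift from boron (boronate 13); both stereocentres are set here (trans).
3. Benzofuran 9 ⇐ Stobbe condensation of furfural with dimethyl succinate, then Ac2O ring closure (builds the benzene ring with the 4-oxy/6-carbon pattern), then redox and protection.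
4. 13 ⇐ 4-bromophenol; 18 ⇐ resorcinol by Ir-catalysed meta C–H borylation, oxidation and triflation.
5. Ring order: furan (bought) → benzene ring A (benzannulation) → no further ring formation; the dihydrofuran arises by dearomatisation of the benzofuran.

Assumption: MOM = CH2OCH3. The ligand antipode that delivers 3S in step 14 is written as (Sp,Sp); if the sense of induction is the opposite, its mirror image is used.

**Route**

Step 1
Reactants: 1 succinic anhydride
Product: 2 dimethyl succinate
Conditions: MeOH, H2SO4 (cat.), reflux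
Reagents that add atoms: methanol CO
Why: Fischer esterification with ring opening of the anhydride, driven by excess methanol.

Step 2
Reactants: 3 furfural; 2 dimethyl succinate
Product: 4 (E)-4-(furan-2-yl)-3-(methoxycarbonyl)but-3-enoic acid
Conditions: NaOMe, MeOH, reflux; then aq HCl
Reagents that add atoms: none
Why: Stobbe condensation, in which the aldol alkoxide lactonises onto the distal ester and E1cB opening gives the (E)-half-ester with the furyl group cis to CH2CO2H, as needed for ring closure.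

Step 3
Reactants: 4 (E)-4-(furan-2-yl)-3-(methoxycarbonyl)but-3-enoic acid
Product: 5 methyl 4-acetoxy-1-benzofuran-6-carboxylate
Conditions: Ac2O, NaOAc, 140 °C
Reagents that add atoms: acetic anhydride CC(=O)OC(C)=O
Why: The mixed anhydride acylates furan C3 intramolecularly (Friedel–Crafts-type benzannulation) and the new phenol is trapped as its acetate, the established entry to 4-oxy-6-carboxybenzofurans.

Step 4
Reactants: 5 methyl 4-acetoxy-1-benzofuran-6-carboxylate
Product: 6 6-(hydroxymethyl)-1-benzofuran-4-ol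
Conditions: LiAlH4, THF, 0 °C → rt
Reagents that add atoms: none
Why: Hydride reduction converts the methyl ester to the benzylic alcohol and cleaves the aryl acetate in the same operation.

Step 5
Reactants: 6 6-(hydroxymethyl)-1-benzofuran-4-ol
Product: 7 4-hydroxy-1-benzofuran-6-carbaldehyde
Conditions: activated MnO2, acetone, rt
Reagents that add atoms: none
Why: MnO2 oxidises benzylic alcohols chemoselectively to aldehydes and leaves the meta-phenol and the furan ring alone.

Step 6
Reactants: 7 4-hydroxy-1-benzofuran-6-carbaldehyde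
Product: 8 6-(1,3-dioxolan-2-yl)-1-benzofuran-4-ol
Conditions: HOCH2CH2OH, PPTS (cat.), PhH, reflux, Dean–Stark
Reagents that add atoms: ethylene glycol OCCO
Why: Acid-catalysed acetalisation with azeotropic water removal masks the aldehyde against the organolithium chemistry of step 14.

Step 7
Reactants: 8 6-(1,3-dioxolan-2-yl)-1-benzofuran-4-ol
Product: 9 2-[4-(methoxymethoxy)-1-benzofuran-6-yl]-1,3-dioxolane
Conditions: MOMCl, i-Pr2NEt, CH2Cl2, 0 °C → rt
Reagents that add atoms: chloromethyl methyl ether COCCl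
Why: O-alkylation of the phenol under basic conditions that leave the acetal intact.

Step 8
Reactants: 10 4-bromophenol
Product: 11 1-bromo-4-(methoxymethoxy)benzene
Conditions: MOMCl, i-Pr2NEt, CH2Cl2, 0 °C → rt
Reagents that add atoms: chloromethyl methyl ether COCCl
Why: Standard MOM protection (O-alkylation) of a phenol.

Step 9
Reactants: 11 1-bromo-4-(methoxymethoxy)benzene
Product: 13 2-[4-(methoxymethoxy)phenyl]-4,4,5,5-tetramethyl-1,3,2-dioxaborolane, via aryllithium 12 (not isolated)
Conditions: n-BuLi, THF, −78 °C; then i-PrOBpin, −78 °C → rt; H2O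
Reagents that add atoms: n-butyllithium [Li]CCCC (lithium of 12); 2-isopropoxy-4,4,5,5-tetramethyl-1,3,2-dioxaborolane CC(C)OB1OC(C)(C)C(C)(C)O1
Why: Bromine–lithium exchange is fast at −78 °C and the aryllithium is trapped by the borate ester (lithiation–borylation).

Step 10
Reactants: 14 resorcinol
Product: 15 1,3-bis(methoxymethoxy)benzene
Conditions: MOMCl (2.4 equiv), i-Pr2NEt, CH2Cl2, 0 °C → rt
Reagents that add atoms: chloromethyl methyl ether COCCl
Why: Double O-alkylation of the two phenols.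

Step 11
Reactants: 15 1,3-bis(methoxymethoxy)benzene
Product: 16 2-[3,5-bis(methoxymethoxy)phenyl]-4,4,5,5-tetramethyl-1,3,2-dioxaborolane
Conditions: [Ir(OMe)(cod)]2 (1.5 mol%), dtbpy (3 mol%), B2pin2 (0.55 equiv), hexane, 60 °C
Reagents that add atoms: bis(pinacolato)diboron CC1(C)OB(OC1(C)C)B1OC(C)(C)C(C)(C)O1
Why: Sterically controlled Ir-catalysed aromatic C–H borylation takes place at C5, the only C–H without an ortho substituent.

Step 12
Reactants: 16 2-[3,5-bis(methoxymethoxy)phenyl]-4,4,5,5-tetramethyl-1,3,2-dioxaborolane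
Product: 17 3,5-bis(methoxymethoxy)phenol
Conditions: 30% H2O2, aq NaOH, THF, 0 °C
Reagents that add atoms: hydrogen peroxide OO
Why: Basic peroxide oxidation of the aryl–boron bond (1,2-aryl shift from B to O) under conditions to which MOM ethers are inert.

Step 13
Reactants: 17 3,5-bis(methoxymethoxy)phenol
Product: 18 3,5-bis(methoxymethoxy)phenyl trifluoromethanesulfonate
Conditions: Tf2O, pyridine, CH2Cl2, 0 °C
Reagents that add atoms: trifluoromethanesulfonic anhydride O=S(=O)(OS(=O)(=O)C(F)(F)F)C(F)(F)F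
Why: O-sulfonylation of the phenol gives a halide-free aryl electrophile for cationic Pd chemistry.

Step 14
Reactants: 9 2-[4-(methoxymethoxy)-1-benzofuran-6-yl]-1,3-dioxolane; 13 2-[4-(methoxymethoxy)phenyl]-4,4,5,5-tetramethyl-1,3,2-dioxaborolane; 18 3,5-bis(methoxymethoxy)phenyl trifluoromethanesulfonate
Product: 21 2-[(2S,3S)-3-[3,5-bis(methoxymethoxy)phenyl]-6-(1,3-dioxolan-2-yl)-4-(methoxymethoxy)-2-[4-(methoxymethoxy)phenyl]-2,3-dihydro-1-benzofuran-2-yl]-4,4,5,5-tetramethyl-1,3,2-dioxaborolane, via 2-lithiobenzofuran 19 (not isolated), via lithium boron-ate complex 20 (not isolated)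
Conditions: 9 (1.05 equiv), n-BuLi (1.0 equiv), THF, −78 °C; 13 (1.0 equiv), −78 → 0 °C; then Pd(OAc)2 (3 mol%), (Sp,Sp)-MandyPhos-type ferrocenyl bisphosphine (3.6 mol%), 18 (1.1 equiv), THF, 60 °C
Reagents that add atoms: n-butyllithium [Li]CCCC (lithium of 19 and 20)
Why: Proposed new method: a Pd-catalysed enantioselective dearomative conjunctive cross-coupling in which the cationic (L*)Pd(aryl)+ from triflate 18 binds the C2=C3 bond of ate complex 20 on the C3 Si face under ligand control and triggers an anti-periplanar 1,2-shift of the 4-(methoxymethoxy)phenyl group from boron to C2, after which C(sp3)–C(sp2) reductive elimination from the C3–Pd species (which has no β-hydrogen, so it cannot re-aromatise by β-hydride elimination) forms the C3–aryl bond with retention, so C3 (S) is set by the catalyst and C2 (S, aryl anti to the C3-aryl, Bpin syn) follows from the anti addition; the closest known reaction types are the Pd/bisphosphine conjunctive cross-coupling of alkenylboron ate complexes with aryl triflates and the Pd-π-allyl-induced dearomative 1,2-boronate shift of indol-2-yl boronates, neither of which has been shown for arylative dearomatisation of a benzofuran-2-yl boronate.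

Step 15
Reactants: 21 the C2-boronate of step 14
Product: 22 2-[(2S,3S)-3-[3,5-bis(methoxymethoxy)phenyl]-4-(methoxymethoxy)-2-[4-(methoxymethoxy)phenyl]-2,3-dihydro-1-benzofuran-6-yl]-1,3-dioxolane
Conditions: TBAF·3H2O, toluene, 45 °C
Reagents that add atoms: none
Why: Fluoride-promoted protodeboronation of a tertiary benzylic boronic ester proceeds with retention, so H takes the place of boron and the two aryl groups stay trans, while C3 is not touched.

Step 16
Reactants: 22 the protected trans-dihydrobenzofuran of step 15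
Product: 23 (2S,3S)-3-(3,5-dihydroxyphenyl)-4-hydroxy-2-(4-hydroxyphenyl)-2,3-dihydro-1-benzofuran-6-carbaldehyde
Conditions: 3 M aq HCl/MeOH/THF (1:3:1), 40 °C, dilute
Reagents that add atoms: water O
Why: Acid-catalysed acetal cleavage removes the four MOM ethers (formaldehyde trapped by methanol) and hydrolyses the dioxolane, and any C2 epimer is equilibrated to the more stable trans isomer by reversible ring opening to the p-hydroxybenzyl cation without affecting C3.

**Compound list**
1 | succinic anhydride | O=C1CCC(=O)O1 | starting material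
2 | dimethyl succinate | COC(=O)CCC(=O)OC | intermediate
3 | furfural (furan-2-carbaldehyde) | O=Cc1ccco1 | starting material
4 | (E)-4-(furan-2-yl)-3-(methoxycarbonyl)but-3-enoic acid | COC(=O)/C(=C/c1ccco1)CC(=O)O | intermediate
5 | methyl 4-acetoxy-1-benzofuran-6-carboxylate | COC(=O)c1cc(OC(C)=O)c2ccoc2c1 | intermediate
6 | 6-(hydroxymethyl)-1-benzofuran-4-ol | OCc1cc(O)c2ccoc2c1 | intermediate
7 | 4-hydroxy-1-benzofuran-6-carbaldehyde | O=Cc1cc(O)c2ccoc2c1 | intermediate
8 | 6-(1,3-dioxolan-2-yl)-1-benzofuran-4-ol | Oc1cc(cc2occc12)C1OCCO1 | intermediate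
9 | 2-[4-(methoxymethoxy)-1-benzofuran-6-yl]-1,3-dioxolane | COCOc1cc(cc2occc12)C1OCCO1 | intermediate
10 | 4-bromophenol | Oc1ccc(Br)cc1 | starting material
11 | 1-bromo-4-(methoxymethoxy)benzene | COCOc1ccc(Br)cc1 | intermediate
12 | [4-(methoxymethoxy)phenyl]lithium | [Li]c1ccc(OCOC)cc1 | intermediate
13 | 2-[4-(methoxymethoxy)phenyl]-4,4,5,5-tetramethyl-1,3,2-dioxaborolane | COCOc1ccc(cc1)B1OC(C)(C)C(C)(C)O1 | intermediate
14 | resorcinol (benzene-1,3-diol) | Oc1cccc(O)c1 | starting material
15 | 1,3-bis(methoxymethoxy)benzene | COCOc1cccc(OCOC)c1 | intermediate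
16 | 2-[3,5-bis(methoxymethoxy)phenyl]-4,4,5,5-tetramethyl-1,3,2-dioxaborolane | COCOc1cc(OCOC)cc(c1)B1OC(C)(C)C(C)(C)O1 | intermediate
17 | 3,5-bis(methoxymethoxy)phenol | COCOc1cc(O)cc(OCOC)c1 | intermediate
18 | 3,5-bis(methoxymethoxy)phenyl trifluoromethanesulfonate | COCOc1cc(OCOC)cc(OS(=O)(=O)C(F)(F)F)c1 | intermediate
19 | [6-(1,3-dioxolan-2-yl)-4-(methoxymethoxy)-1-benzofuran-2-yl]lithium | [Li]c1cc2c(OCOC)cc(cc2o1)C1OCCO1 | intermediate
20 | lithium [6-(1,3-dioxolan-2-yl)-4-(methoxymethoxy)-1-benzofuran-2-yl][4-(methoxymethoxy)phenyl](pinacolato)borate | [Li+].COCOc1ccc(cc1)[B-]1(OC(C)(C)C(C)(C)O1)c1cc2c(OCOC)cc(cc2o1)C1OCCO1 | intermediate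
21 | 2-[(2S,3S)-3-[3,5-bis(methoxymethoxy)phenyl]-6-(1,3-dioxolan-2-yl)-4-(methoxymethoxy)-2-[4-(methoxymethoxy)phenyl]-2,3-dihydro-1-benzofuran-2-yl]-4,4,5,5-tetramethyl-1,3,2-dioxaborolane | C1COC(O1)c1cc(OCOC)c2c(c1)O[C@](B1OC(C)(C)C(C)(C)O1)(c1ccc(OCOC)cc1)[C@H]2c1cc(OCOC)cc(OCOC)c1 | intermediate
22 | 2-[(2S,3S)-3-[3,5-bis(methoxymethoxy)phenyl]-4-(methoxymethoxy)-2-[4-(methoxymethoxy)phenyl]-2,3-dihydro-1-benzofuran-6-yl]-1,3-dioxolane | C1COC(O1)c1cc(OCOC)c2c(c1)O[C@H](c1ccc(OCOC)cc1)[C@H]2c1cc(OCOC)cc(OCOC)c1 | intermediate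
23 | (2S,3S)-3-(3,5-dihydroxyphenyl)-4-hydroxy-2-(4-hydroxyphenyl)-2,3-dihydro-1-benzofuran-6-carbaldehyde | O=Cc1cc(O)c2c(c1)O[C@H](c1ccc(O)cc1)[C@H]2c1cc(O)cc(O)c1 | target

**Totals**
Total step count: 16. Longest linear sequence: 10 steps (1–7, then 14–16), i.e. 10/16 of the total.

**The three steps most likely to fail**

Step 14 (the proposed new step). Likely failure modes are direct boron-to-palladium transfer (Suzuki-type biaryls), syn-β-boryl elimination from the C3–Pd species back to an aromatic benzofuran, or low enantioselectivity. The fallback uses only known reactions, sets out from 9 and comes back to the route at 23. Pd-catalysed direct C2–H arylation of 9 with bromide 11 (Pd(OAc)2, PCy3·HBF4, PivOH, K2CO3, DMA, 100 °C) gives 2-[4-(methoxymethoxy)-2-[4-(methoxymethoxy)phenyl]-1-benzofuran-6-yl]-1,3-dioxolane F1. NBS in DMF at 0 °C brominates the nucleophilic C3 to give 2-[3-bromo-4-(methoxymethoxy)-2-[4-(methoxymethoxy)phenyl]-1-benzofuran-6-yl]-1,3-dioxolane F2. Suzuki–Miyaura coupling of F2 with boronate 16 (Pd(dppf)Cl2, K3PO4, dioxane/H2O, 90 °C) gives 2-[3-[3,5-bis(methoxymethoxy)phenyl]-4-(methoxymethoxy)-2-[4-(methoxymethoxy)phenyl]-1-benzofuran-6-yl]-1,3-dioxolane F3. Heterogeneous hydrogenation (H2, 50 bar, Pd/C, EtOAc) adds cis and gives racemic cis-2-[3-[3,5-bis(methoxymethoxy)phenyl]-4-(methoxymethoxy)-2-[4-(methoxymethoxy)phenyl]-2,3-dihydro-1-benzofuran-6-yl]-1,3-dioxolane F4. The conditions of step 16, run longer, then deprotect F4 and epimerise C2 to the trans series, giving 23 together with its enantiomer (2R,3R)-3-(3,5-dihydroxyphenyl)-4-hydroxy-2-(4-hydroxyphenyl)-2,3-dihydro-1-benzofuran-6-carbaldehyde F5, which is removed by preparative chiral HPLC. This fallback gives up the asymmetric catalysis and half of the material.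

Step 15. The α-aryloxy tertiary boronate may protodeboronate sluggishly or with side reactions under fluoride. The fallback changes from a polar to a radical C–B cleavage, sets out from 21 and comes back at 22. Phenyllithium (THF, −78 °C) adds to boron to give lithium [(2S,3S)-3-[3,5-bis(methoxymethoxy)phenyl]-6-(1,3-dioxolan-2-yl)-4-(methoxymethoxy)-2-[4-(methoxymethoxy)phenyl]-2,3-dihydro-1-benzofuran-2-yl](phenyl)(pinacolato)borate F6. Single-electron oxidation of F6 by an excited Ir photocatalyst (blue LEDs, rt) releases the C2 benzylic radical, which abstracts hydrogen from thiophenol to give 22. The radical can also be quenched from the other face to give the C2 epimer 2-[(2R,3S)-3-[3,5-bis(methoxymethoxy)phenyl]-4-(methoxymethoxy)-2-[4-(methoxymethoxy)phenyl]-2,3-dihydro-1-benzofuran-6-yl]-1,3-dioxolane F7. This does not matter, because C3 is untouched and step 16 equilibrates C2, so 22 and F7 both lead to 23.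

Step 16. Under protic acid the free aldehyde or the released formaldehyde may condense with the electron-rich resorcinol ring. The fallback separates the two unmasking events and avoids protic acid in the second one; it sets out from 22 and comes back at 23. Mild transacetalisation (PPTS, acetone/H2O, 40 °C) removes only the dioxolane and gives (2S,3S)-3-[3,5-bis(methoxymethoxy)phenyl]-4-(methoxymethoxy)-2-[4-(methoxymethoxy)phenyl]-2,3-dihydro-1-benzofuran-6-carbaldehyde F8. TMSOTf with 2,2′-bipyridyl (CH2Cl2, 0 °C) then converts the aryl MOM ethers into silyl ethers, giving (2S,3S)-3-[3,5-bis(trimethylsilyloxy)phenyl]-4-(trimethylsilyloxy)-2-[4-(trimethylsilyloxy)phenyl]-2,3-dihydro-1-benzofuran-6-carbaldehyde F9 in the flask, and addition of water hydrolyses F9 to 23. Because this variant does not equilibrate C2, it requires diastereomerically pure 22.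

**Further compounds**
F1 | step 14 | 2-[4-(methoxymethoxy)-2-[4-(methoxymethoxy)phenyl]-1-benzofuran-6-yl]-1,3-dioxolane | COCOc1ccc(cc1)-c1cc2c(OCOC)cc(cc2o1)C1OCCO1
F2 | step 14 | 2-[3-bromo-4-(methoxymethoxy)-2-[4-(methoxymethoxy)phenyl]-1-benzofuran-6-yl]-1,3-dioxolane | COCOc1ccc(cc1)-c1oc2cc(cc(OCOC)c2c1Br)C1OCCO1
F3 | step 14 | 2-[3-[3,5-bis(methoxymethoxy)phenyl]-4-(methoxymethoxy)-2-[4-(methoxymethoxy)phenyl]-1-benzofuran-6-yl]-1,3-dioxolane | COCOc1ccc(cc1)-c1oc2cc(cc(OCOC)c2c1-c1cc(OCOC)cc(OCOC)c1)C1OCCO1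
F4 | step 14 | racemic cis-2-[3-[3,5-bis(methoxymethoxy)phenyl]-4-(methoxymethoxy)-2-[4-(methoxymethoxy)phenyl]-2,3-dihydro-1-benzofuran-6-yl]-1,3-dioxolane (the 2S,3R enantiomer is drawn) | C1COC(O1)c1cc(OCOC)c2c(c1)O[C@H](c1ccc(OCOC)cc1)[C@@H]2c1cc(OCOC)cc(OCOC)c1
F5 | step 14 | (2R,3R)-3-(3,5-dihydroxyphenyl)-4-hydroxy-2-(4-hydroxyphenyl)-2,3-dihydro-1-benzofuran-6-carbaldehyde | O=Cc1cc(O)c2c(c1)O[C@@H](c1ccc(O)cc1)[C@@H]2c1cc(O)cc(O)c1
F6 | step 15 | lithium [(2S,3S)-3-[3,5-bis(methoxymethoxy)phenyl]-6-(1,3-dioxolan-2-yl)-4-(methoxymethoxy)-2-[4-(methoxymethoxy)phenyl]-2,3-dihydro-1-benzofuran-2-yl](phenyl)(pinacolato)borate | [Li+].C1COC(O1)c1cc(OCOC)c2c(c1)O[C@]([B-]1(c3ccccc3)OC(C)(C)C(C)(C)O1)(c1ccc(OCOC)cc1)[C@H]2c1cc(OCOC)cc(OCOC)c1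
F7 | step 15 | 2-[(2R,3S)-3-[3,5-bis(methoxymethoxy)phenyl]-4-(methoxymethoxy)-2-[4-(methoxymethoxy)phenyl]-2,3-dihydro-1-benzofuran-6-yl]-1,3-dioxolane | C1COC(O1)c1cc(OCOC)c2c(c1)O[C@@H](c1ccc(OCOC)cc1)[C@H]2c1cc(OCOC)cc(OCOC)c1
F8 | step 16 | (2S,3S)-3-[3,5-bis(methoxymethoxy)phenyl]-4-(methoxymethoxy)-2-[4-(methoxymethoxy)phenyl]-2,3-dihydro-1-benzofuran-6-carbaldehyde | O=Cc1cc(OCOC)c2c(c1)O[C@H](c1ccc(OCOC)cc1)[C@H]2c1cc(OCOC)cc(OCOC)c1
F9 | step 16 | (2S,3S)-3-[3,5-bis(trimethylsilyloxy)phenyl]-4-(trimethylsilyloxy)-2-[4-(trimethylsilyloxy)phenyl]-2,3-dihydro-1-benzofuran-6-carbaldehyde | O=Cc1cc(O[Si](C)(C)C)c2c(c1)O[C@H](c1ccc(O[Si](C)(C)C)cc1)[C@H]2c1cc(O[Si](C)(C)C)cc(O[Si](C)(C)C)c1
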